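The cis-decalin is disconnected at C4–C5 and C9–C10, which unfolds ring A (C1–C5, C10) and ring B (C5–C10) into a head-to-tail chain with alkenes C3=C4 (E), C5=C10 (Z, neryl) and C8=C9 (allylsilane). One bromonium-initiated, allylsilane-terminated bicyclisation should close both rings and set C3, C4, C5, C9 and C10. Anti addition across the Z C5=C10 alkene encodes the cis fusion with the C4 and C10 methyls cis, and loss of silicon leaves the C8 methylidene. The precursor is a nerol-derived (4E,8Z,12Z)-trienoate bearing CH2SiMe3 on C8 and a silyl ether on C11. Later the C15 carboxylate inverts C3–Br to C3–O, and the pyranone is joined to C11 by Negishi coupling.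

Key step: step 10

Remarks on the chemistry
- Numbering: decalin C1–C10 (ring A = C1–C5 and C10, ring B = C5–C10). C10 carries the angular methyl, C5 is the ring-fusion CH, C4 is quaternary (methyl and chain C12–C13–C15), C3 is the carbinol carbon, C8 the methylidene carbon, C9 the CH bearing C11. α is the face carrying the C10 methyl, H5 and the C4 methyl; β is the other face. CIP descriptors refer to this numbering.
- The alkene geometries of the cyclisation precursor and the configuration of the bromodecalin were re-derived from chair–chair anti addition and compared with the target. They agree: bromine is α (equatorial), and inversion puts O3 β as in the target. Neither structure needs a change.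
- Design changes to the supply and the endgame: the allylsilane is unveiled last from an alkenyl iodide, and C6–C7 is made by alkylating a propargyl dianion, not by an allyl–allyl coupling that would risk transposition and Z/E scrambling. The lactonisation avoids silver, so C3 never becomes a cation beside quaternary C4.
- Assumption: the antipode of the chiral Lewis base that brominates the required C3=C4 face is found by testing both enantiomers; the route is written for that antipode.

Step 1
Reactants: 1 nerol [(2Z)-3,7-dimethylocta-2,6-dien-1-ol]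
Product: 2 neryl bromide [(2Z)-1-bromo-3,7-dimethylocta-2,6-diene]
Conditions: PBr3 (0.4 equiv), Et2O, −10 °C
Reagents that add atoms: phosphorus tribromide, BrP(Br)Br
Why: Bromination of a primary allylic alcohol through its phosphite ester (SN2 by bromide) at low temperature should keep the Z alkene and avoid allylic transposition.

Step 2
Reactants: 2 neryl bromide; 3 propargyl bromide (3-bromoprop-1-yne)
Product: 5 (6Z)-7,11-dimethyldodeca-6,10-dien-2-yn-1-ol, via lithium acetylide 4 (not isolated)
Conditions: 3, n-BuLi (2 equiv), TMEDA, Et2O, −78 °C; then 2, −78 °C→rt; then (CH2O)n, THF, rt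
Reagents that add atoms: propargyl bromide (3), C#CCBr; paraformaldehyde (as formaldehyde), C=O
Why: 1,3-Dilithiopropyne made in the flask alkylates the allylic bromide at its sp3 carbanion (SN2, Z geometry kept), and the remaining lithium acetylide 4 is hydroxymethylated by formaldehyde (acetylide addition to an aldehyde).

Step 3
Reactants: 5 (6Z)-7,11-dimethyldodeca-6,10-dien-2-yn-1-ol
Product: 6 (2Z,6Z)-3-iodo-7,11-dimethyldodeca-2,6,10-trien-1-ol
Conditions: NaAlH2(OCH2CH2OMe)2, THF, 0 °C→rt; EtOAc; then I2, −78 °C
Reagents that add atoms: iodine, II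
Why: Hydroxyl-directed trans-hydroalumination of the propargylic alcohol places aluminium on C8 cis to CH2O (five-membered alkoxyalanate), and iodinolysis with retention should give the alkenyl iodide with iodine cis to C11, which fixes the later allylsilane geometry (C11 trans to C7); the isolated alkenes are inert.

Step 4
Reactants: 6 (2Z,6Z)-3-iodo-7,11-dimethyldodeca-2,6,10-trien-1-ol
Product: 7 tert-butyl{[(2Z,6Z)-3-iodo-7,11-dimethyldodeca-2,6,10-trien-1-yl]oxy}diphenylsilane
Conditions: TBDPSCl, imidazole, CH2Cl2, rt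
Reagents that add atoms: tert-butyl(chloro)diphenylsilane, CC(C)(C)[Si](Cl)(c1ccccc1)c1ccccc1
Why: Standard silylation of a primary allylic alcohol; the bulky silyl ether later screens the C8=C9 alkene from the bromenium carrier.

Step 5
Reactants: 7 tert-butyl{[(2Z,6Z)-3-iodo-7,11-dimethyldodeca-2,6,10-trien-1-yl]oxy}diphenylsilane
Product: 8 (2E,6Z,10Z)-12-[(tert-butyldiphenylsilyl)oxy]-10-iodo-2,6-dimethyldodeca-2,6,10-trien-1-ol
Conditions: SeO2 (cat.), t-BuOOH, salicylic acid (cat.), CH2Cl2, 0 °C→rt; then NaBH4, MeOH, 0 °C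
Reagents that add atoms: selenium dioxide, O=[Se]=O; tert-butyl hydroperoxide, CC(C)(C)OO
Why: Riley allylic oxidation (ene reaction, then [2,3]-sigmatropic shift) is selective for the E methyl of the terminal isopropylidene and gives the E allylic alcohol; the iodo-alkene is deactivated, and the borohydride finish returns any enal to the alcohol.

Step 6
Reactants: 8 (2E,6Z,10Z)-12-[(tert-butyldiphenylsilyl)oxy]-10-iodo-2,6-dimethyldodeca-2,6,10-trien-1-ol
Product: 9 {[(2Z,6Z,10E)-12-bromo-3-iodo-7,11-dimethyldodeca-2,6,10-trien-1-yl]oxy}(tert-butyl)diphenylsilane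
Conditions: CBr4, PPh3, CH2Cl2, 0 °C
Reagents that add atoms: carbon tetrabromide, BrC(Br)(Br)Br
Why: The Appel reaction converts the primary allylic alcohol into the bromide under neutral conditions without touching the alkenyl iodide, the silyl ether or the alkene geometries.

Step 7
Reactants: 9 allylic bromide; 10 dimethyl malonate
Product: 11 dimethyl 2-[(2E,6Z,10Z)-12-[(tert-butyldiphenylsilyl)oxy]-10-iodo-2,6-dimethyldodeca-2,6,10-trien-1-yl]propanedioate
Conditions: 10 (3 equiv), NaH, THF, 0 °C→rt
Reagents that add atoms: dimethyl malonate (10), COC(=O)CC(=O)OC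
Why: Malonic ester alkylation (SN2 at the primary allylic bromide) adds C13 and C15; excess malonate suppresses dialkylation.

Step 8
Reactants: 11 malonate
Product: 12 methyl (4E,8Z,12Z)-14-[(tert-butyldiphenylsilyl)oxy]-12-iodo-4,8-dimethyltetradeca-4,8,12-trienoate
Conditions: LiCl, H2O, DMSO, 150 °C
Reagents that add atoms: none
Why: Krapcho dealkoxycarbonylation removes one ester under neutral conditions that the alkenyl iodide, the silyl ether and the three alkenes should tolerate.

Step 9
Reactants: 12 alkenyl iodide ester; 13 (trimethylsilyl)methylmagnesium chloride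
Product: 14 methyl (4E,8Z,12Z)-14-[(tert-butyldiphenylsilyl)oxy]-4,8-dimethyl-12-[(trimethylsilyl)methyl]tetradeca-4,8,12-trienoate
Conditions: 13, ZnCl2, THF, 0 °C; then 12, Pd(PPh3)4 (5 mol %), THF, rt→45 °C
Reagents that add atoms: (trimethylsilyl)methylmagnesium chloride (13), C[Si](C)(C)C[Mg]Cl
Why: Negishi coupling of the alkenyl iodide with the zinc reagent made in the flask proceeds with retention of alkene geometry and spares the methyl ester; the acid-sensitive allylsilane appears only one step before it is used.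

Step 10
Reactants: 14 (4E,8Z,12Z)-dienyl allylsilane ester
Product: 15 methyl 3-[(3R,4R,5R,9S,10R)-3α-bromo-9β-{[(tert-butyldiphenylsilyl)oxy]methyl}-4α,10α-dimethyl-8-methylidene-5αH-decalin-4β-yl]propanoate (cis-fused)
Conditions: NBS (1.1 equiv), chiral BINOL-derived thiophosphoramide Lewis base (10 mol %), toluene/CH2Cl2, −78 °C
Reagents that add atoms: N-bromosuccinimide, O=C1CCC(=O)N1Br
Why: Proposed new method: the chiral Lewis base relays Br+ from NBS to the C3=C4 alkene, C5 of the Z alkene opens the bromonium at C4 anti to bromine, C9 of the allylsilane takes the emerging C10 cation anti to the new C4–C5 bond, and the β-silyl cation at C8 sheds silicon to leave the C8 methylidene. The closest known reaction types are enantioselective bromonium-initiated polyene cyclisations of E-polyprenoids and allylsilane-terminated cation–olefin bicyclisations, neither known for a Z central alkene. Ring A (C1–C5, C10) closes 6-endo by the C4–C5 bond and ring B (C5–C10) closes 6-endo by the C9–C10 bond, each through a chair. C3 is set by the face on which the promoter places bromine, C4 by anti opening of the E-alkene bromonium (methyl axial, chain equatorial, Br cis to the C4 methyl), C5 and C10 by anti addition across the Z alkene (cis fusion, C10 methyl cis to C4 methyl), and C9 by the ring B chair, in which the C11-trans-to-C7 allylsilane geometry puts C11 equatorial and trans to the C10 methyl. The step needs site selectivity for C3=C4 and concerted capture of C10: C3=C4 is the least hindered alkene, the C8=C9 alkene is screened by CH2SiMe3 and CH2OTBDPS and deactivated by its allylic oxygen, the methyl ester is the least nucleophilic carboxyl derivative, and low temperature in a non-polar medium keeps the chain folded so that the allylsilane traps C10 before any bond rotation.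

Step 11
Reactants: 15 3α-bromo cis-decalin ester
Product: 17 cis-fused δ-lactone (3S,4R,5R,9S,10R) with O3β–C15(=O) and 9β-CH2OTBDPS, via cesium carboxylate 16 (not isolated)
Conditions: CsOH·H2O (1.1 equiv), THF/H2O, rt; evaporate; DMF, 80 °C
Reagents that add atoms: cesium hydroxide, [Cs+].[OH-]
Why: Saponification, then intramolecular SN2 displacement of the secondary bromide by the carboxylate (6-exo-tet lactonisation), should invert C3 and give the cis-fused δ-lactone with O3 β (axial) and C12 equatorial; the cesium salt in a dipolar aprotic solvent keeps the reaction on the SN2 path.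

Step 12
Reactants: 17 δ-lactone
Product: 18 (3S,4R,5R,9S,10R)-9β-{[(tert-butyldiphenylsilyl)oxy]methyl}-4β-(3-hydroxy-3-methylbutyl)-4α,10α-dimethyl-8-methylidene-5αH-decalin-3β-ol
Conditions: MeLi (4 equiv), THF, −78→0 °C
Reagents that add atoms: methyllithium, [Li]C
Why: Two-fold addition of methyllithium to the δ-lactone (through the methyl ketone) gives the tertiary carbinol at C15 and frees O3; the silyl ether and the 1,1-disubstituted alkene are inert and no stereocentre is touched.

Step 13
Reactants: 18 diol silyl ether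
Product: 19 (3S,4R,5R,9S,10R)-9β-(hydroxymethyl)-4β-(3-hydroxy-3-methylbutyl)-4α,10α-dimethyl-8-methylidene-5αH-decalin-3β-ol
Conditions: Bu4NF, THF, rt
Reagents that add atoms: none
Why: Fluoride cleavage of the silyl ether gives a triol whose hydroxyls differ by class (primary, hindered secondary, tertiary), which the next three steps exploit.

Step 14
Reactants: 19 triol
Product: 20 (3S,4R,5R,9S,10R)-4β-(3-hydroxy-3-methylbutyl)-9β-(iodomethyl)-4α,10α-dimethyl-8-methylidene-5αH-decalin-3β-ol
Conditions: I2, PPh3, imidazole, THF, 0 °C→rt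
Reagents that add atoms: iodine, II
Why: Appel-type iodination (PPh3/I2/imidazole) is selective for the primary hydroxyl over the hindered secondary and the tertiary one, and substitutes at C11 by SN2, so C9 is untouched.

Step 15
Reactants: 20 iodo diol
Product: 21 3β-triethylsilyl ether of 20 (tertiary hydroxyl free)
Conditions: TESCl, imidazole, DMAP (cat.), CH2Cl2, rt
Reagents that add atoms: chlorotriethylsilane, CC[Si](Cl)(CC)CC
Why: Silyl chlorides with imidazole silylate secondary but not tertiary alcohols, so only O3 is protected; the triethylsilyl group is small enough for the hindered axial hydroxyl and can later be removed without harming a formate.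

Step 16
Reactants: 21 3β-silyl ether
Product: 22 4-[(3S,4R,5R,9S,10R)-9β-(iodomethyl)-4α,10α-dimethyl-8-methylidene-3β-(triethylsilyloxy)-5αH-decalin-4β-yl]-2-methylbutan-2-yl formate
Conditions: acetic formic anhydride, pyridine, CH2Cl2, 0 °C→rt
Reagents that add atoms: acetic formic anhydride, CC(=O)OC=O
Why: Formyl transfer from the mixed anhydride (its formyl carbonyl is the more electrophilic) esterifies the only free hydroxyl, the tertiary one; pyridine buffers the acid, so the silyl ether and the methylidene should survive.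

Step 17
Reactants: 23 methyl acetoacetate; 24 malonyl dichloride
Product: 25 methyl 4-hydroxy-6-methyl-2-oxo-2H-pyran-5-carboxylate
Conditions: 24, CH2Cl2, 0 °C→40 °C
Reagents that add atoms: malonyl dichloride (24), O=C(Cl)CC(=O)Cl
Why: C-Acylation of the β-keto ester by malonyl dichloride, then O-cyclisation of the acetyl enol onto the second acid chloride (classical malonyl chloride pyranone synthesis), builds the 4-hydroxy-2-pyranone with methyl and ester in place.

Step 18
Reactants: 25 hydroxypyranone
Product: 26 methyl 6-methoxy-2-methyl-4-oxo-4H-pyran-3-carboxylate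
Conditions: MeOTf, CH2Cl2, rt; aq. NaHCO3
Reagents that add atoms: methyl trifluoromethanesulfonate, COS(=O)(=O)C(F)(F)F
Why: A hard methylating agent O-methylates a 4-hydroxy-2-pyranone at the ring carbonyl oxygen and, after loss of the proton, gives the 2-methoxy-4-pyranone rather than the 4-methoxy-2-pyranone; the C4 hydroxyl is held in a hydrogen bond to the neighbouring ester.

Step 19
Reactants: 26 methoxypyranone
Product: 27 methyl 5-iodo-6-methoxy-2-methyl-4-oxo-4H-pyran-3-carboxylate
Conditions: NIS, CF3CO2H (cat.), MeCN, rt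
Reagents that add atoms: N-iodosuccinimide, O=C1CCC(=O)N1I
Why: Electrophilic iodination occurs at the only ring CH, the nucleophilic α-carbon of the methoxy-enone lying between C=O and C–OMe.

Step 20
Reactants: 22 iodo formate; 27 iodopyranone
Product: 29 3-O-triethylsilyl ether of the target, via alkylzinc iodide 28 (not isolated)
Conditions: Zn dust, LiCl, THF, 40 °C; then 27, Pd(OAc)2 (5 mol %), SPhos (10 mol %), THF, rt→45 °C
Reagents that add atoms: none
Why: Zinc insertion into the primary iodide gives alkylzinc 28, and Negishi sp3–sp2 coupling with the α-iodo-enone-type pyranone forms the C11–pyranone bond; the organozinc tolerates formate, silyl ether and the pyranone ester, and the bulky biarylphosphine disfavours β-hydride elimination.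

Step 21
Reactants: 29 silyl-protected target
Product: 30 CNP0292250.1, (3S,4R,5R,9S,10S)
Conditions: HF·pyridine, pyridine, THF, 0 °C→rt
Reagents that add atoms: none
Why: Buffered HF·pyridine cleaves the triethylsilyl ether by fluoride attack at silicon under conditions that should leave the tertiary formate, the methoxypyranone and the methylidene intact.

Compound list
1 | nerol, (2Z)-3,7-dimethylocta-2,6-dien-1-ol | CC(C)=CCC/C(C)=C\CO | starting material
2 | neryl bromide, (2Z)-1-bromo-3,7-dimethylocta-2,6-diene | CC(C)=CCC/C(C)=C\CBr | intermediate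
3 | propargyl bromide, 3-bromoprop-1-yne | C#CCBr | starting material
4 | lithium (5Z)-6,10-dimethylundeca-5,9-dien-1-yn-1-ide | [Li]C#CCC/C=C(C)\CCC=C(C)C | intermediate
5 | (6Z)-7,11-dimethyldodeca-6,10-dien-2-yn-1-ol | OCC#CCC/C=C(C)\CCC=C(C)C | intermediate
6 | (2Z,6Z)-3-iodo-7,11-dimethyldodeca-2,6,10-trien-1-ol | OC/C=C(\I)CC/C=C(C)\CCC=C(C)C | intermediate
7 | tert-butyl{[(2Z,6Z)-3-iodo-7,11-dimethyldodeca-2,6,10-trien-1-yl]oxy}diphenylsilane | CC(C)(C)[Si](c1ccccc1)(c1ccccc1)OC/C=C(\I)CC/C=C(C)\CCC=C(C)C | intermediate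
8 | (2E,6Z,10Z)-12-[(tert-butyldiphenylsilyl)oxy]-10-iodo-2,6-dimethyldodeca-2,6,10-trien-1-ol | OC/C(C)=C/CC/C(C)=C\CC/C(I)=C/CO[Si](c1ccccc1)(c1ccccc1)C(C)(C)C | intermediate
9 | {[(2Z,6Z,10E)-12-bromo-3-iodo-7,11-dimethyldodeca-2,6,10-trien-1-yl]oxy}(tert-butyl)diphenylsilane | BrC/C(C)=C/CC/C(C)=C\CC/C(I)=C/CO[Si](c1ccccc1)(c1ccccc1)C(C)(C)C | intermediate
10 | dimethyl malonate | COC(=O)CC(=O)OC | starting material
11 | dimethyl 2-[(2E,6Z,10Z)-12-[(tert-butyldiphenylsilyl)oxy]-10-iodo-2,6-dimethyldodeca-2,6,10-trien-1-yl]propanedioate | COC(=O)C(C(=O)OC)C/C(C)=C/CC/C(C)=C\CC/C(I)=C/CO[Si](c1ccccc1)(c1ccccc1)C(C)(C)C | intermediate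
12 | methyl (4E,8Z,12Z)-14-[(tert-butyldiphenylsilyl)oxy]-12-iodo-4,8-dimethyltetradeca-4,8,12-trienoate | COC(=O)CC/C(C)=C/CC/C(C)=C\CC/C(I)=C/CO[Si](c1ccccc1)(c1ccccc1)C(C)(C)C | intermediate
13 | (trimethylsilyl)methylmagnesium chloride | C[Si](C)(C)C[Mg]Cl | starting material
14 | methyl (4E,8Z,12Z)-14-[(tert-butyldiphenylsilyl)oxy]-4,8-dimethyl-12-[(trimethylsilyl)methyl]tetradeca-4,8,12-trienoate (cyclisation precursor) | COC(=O)CC/C(C)=C/CC/C(C)=C\CC/C(C[Si](C)(C)C)=C/CO[Si](c1ccccc1)(c1ccccc1)C(C)(C)C | intermediate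
15 | methyl 3-[(3R,4R,5R,9S,10R)-3α-bromo-9β-{[(tert-butyldiphenylsilyl)oxy]methyl}-4α,10α-dimethyl-8-methylidene-5αH-decalin-4β-yl]propanoate (cis-fused) | C=C1CC[C@H]2[C@@](C)(CCC(=O)OC)[C@H](Br)CC[C@@]2(C)[C@H]1CO[Si](c1ccccc1)(c1ccccc1)C(C)(C)C | intermediate
16 | cesium carboxylate of 15 (C15 carboxylate, 3α-bromide) | C=C1CC[C@H]2[C@@](C)(CCC(=O)[O-])[C@H](Br)CC[C@@]2(C)[C@H]1CO[Si](c1ccccc1)(c1ccccc1)C(C)(C)C.[Cs+] | intermediate
17 | cis-fused δ-lactone, (3S,4R,5R,9S,10R): O3β–C15(=O)–C13–C12–C4 ring, 9β-CH2OTBDPS, 4α,10α-dimethyl, 8-methylidene, 5αH | C=C1CC[C@H]2[C@@]3(C)CCC(=O)O[C@H]3CC[C@@]2(C)[C@H]1CO[Si](c1ccccc1)(c1ccccc1)C(C)(C)C | intermediate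
18 | (3S,4R,5R,9S,10R)-9β-{[(tert-butyldiphenylsilyl)oxy]methyl}-4β-(3-hydroxy-3-methylbutyl)-4α,10α-dimethyl-8-methylidene-5αH-decalin-3β-ol | C=C1CC[C@H]2[C@@](C)(CCC(C)(C)O)[C@@H](O)CC[C@@]2(C)[C@H]1CO[Si](c1ccccc1)(c1ccccc1)C(C)(C)C | intermediate
19 | (3S,4R,5R,9S,10R)-9β-(hydroxymethyl)-4β-(3-hydroxy-3-methylbutyl)-4α,10α-dimethyl-8-methylidene-5αH-decalin-3β-ol | C=C1CC[C@H]2[C@@](C)(CCC(C)(C)O)[C@@H](O)CC[C@@]2(C)[C@H]1CO | intermediate
20 | (3S,4R,5R,9S,10R)-4β-(3-hydroxy-3-methylbutyl)-9β-(iodomethyl)-4α,10α-dimethyl-8-methylidene-5αH-decalin-3β-ol | C=C1CC[C@H]2[C@@](C)(CCC(C)(C)O)[C@@H](O)CC[C@@]2(C)[C@H]1CI | intermediate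
21 | 3β-triethylsilyl ether of 20 | C=C1CC[C@H]2[C@@](C)(CCC(C)(C)O)[C@@H](O[Si](CC)(CC)CC)CC[C@@]2(C)[C@H]1CI | intermediate
22 | 4-[(3S,4R,5R,9S,10R)-9β-(iodomethyl)-4α,10α-dimethyl-8-methylidene-3β-(triethylsilyloxy)-5αH-decalin-4β-yl]-2-methylbutan-2-yl formate | C=C1CC[C@H]2[C@@](C)(CCC(C)(C)OC=O)[C@@H](O[Si](CC)(CC)CC)CC[C@@]2(C)[C@H]1CI | intermediate
23 | methyl acetoacetate | COC(=O)CC(C)=O | starting material
24 | malonyl dichloride | O=C(Cl)CC(=O)Cl | starting material
25 | methyl 4-hydroxy-6-methyl-2-oxo-2H-pyran-5-carboxylate | COC(=O)c1c(O)cc(=O)oc1C | intermediate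
26 | methyl 6-methoxy-2-methyl-4-oxo-4H-pyran-3-carboxylate | COC(=O)c1c(C)oc(OC)cc1=O | intermediate
27 | methyl 5-iodo-6-methoxy-2-methyl-4-oxo-4H-pyran-3-carboxylate | COC(=O)c1c(C)oc(OC)c(I)c1=O | intermediate
28 | alkylzinc iodide from 22 (C11–ZnI) | C=C1CC[C@H]2[C@@](C)(CCC(C)(C)OC=O)[C@@H](O[Si](CC)(CC)CC)CC[C@@]2(C)[C@H]1C[Zn]I | intermediate
29 | 3-O-triethylsilyl ether of the target, (3S,4R,5R,9S,10S) | C=C1CC[C@H]2[C@@](C)(CCC(C)(C)OC=O)[C@@H](O[Si](CC)(CC)CC)CC[C@@]2(C)[C@H]1Cc1c(OC)oc(C)c(C(=O)OC)c1=O | intermediate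
30 | CNP0292250.1, (3S,4R,5R,9S,10S): 3β-hydroxy, 4α,10α-dimethyl, 4β-(3-formyloxy-3-methylbutyl), 8-methylidene, 5αH, 9β-[(2-methoxy-5-methoxycarbonyl-6-methyl-4-oxo-4H-pyran-3-yl)methyl] | C=C1CC[C@H]2[C@@](C)(CCC(C)(C)OC=O)[C@@H](O)CC[C@@]2(C)[C@H]1Cc1c(OC)oc(C)c(C(=O)OC)c1=O | target

Total step count: 21. Longest linear sequence: 18 steps from nerol (steps 1–16, 20 and 21); the pyranone branch is steps 17–19.

Steps most likely to fail

Step 10 (new method). Bromenium may be transferred to the wrong π system (bromodesilylation of the allylsilane, or attack at C5=C10). The bromonium may be intercepted by the ester carbonyl, the C10 cation may be captured stepwise with loss of the cis fusion, or the two faces of C3=C4 may be poorly discriminated. The fallback installs the initiator beforehand as an epoxide, using known reactions only; it sets out from alkenyl iodide ester 12 and comes back at lactone 17. Saponification (LiOH, THF/H2O) gives the carboxylic acid F1. Catalytic asymmetric bromolactonisation (NBS, cinchona-derived amino-thiocarbamate catalyst, −60 °C) is site-selective for C3=C4 because the carboxylate can only reach C4, and gives the bromo γ-lactone F2 (C4–O and C3–Br anti). K2CO3 in MeOH opens the lactone, and the C4 alkoxide displaces bromide with inversion to give the trans-epoxy methyl ester F3. Negishi coupling as in step 9 gives the epoxy allylsilane F4. MeAlCl2 (CH2Cl2, −78 °C) triggers the epoxide-initiated, allylsilane-terminated bicyclisation to the 3α-hydroxy cis-decalin ester F5 (oxygen anti to C5, hence on the face of the C4 methyl). Dess–Martin periodinane gives the 3-ketone F6. LiBH(s-Bu)3 (THF, −78 °C) should attack from the equatorial direction to give the axial 3β-hydroxy ester F7 as its alkoxide, which closes onto the ester on warming to give 17.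

Step 11. E2 loss of HBr, or ionisation with a shift from quaternary C4, may outrun the hindered backside attack at the neopentyl-type C3. The fallback turns the elimination into the productive path; it sets out from bromo ester 15 and comes back at lactone 17. After saponification to carboxylate 16, KOt-Bu in DMSO (rt→50 °C) completes the E2 to the Δ2-ene acid F8 (C2=C3; only C2 carries hydrogen). I2/NaHCO3 (MeCN/H2O, 0 °C) gives the iodolactone F9 by anti addition: the carboxylate tethered on the β face of C4 can only reach C3 from the β face, so O3 becomes β (axial) and iodine at C2 α. Bu3SnH/AIBN (toluene, 80 °C) removes iodine by radical reduction and gives 17.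

Step 20. Zinc insertion into the β-branched homoallylic iodide may be sluggish, the alkylzinc may be protonated, or the alkylpalladium may undergo β-hydride elimination to the 8,9-bis-methylidene diene. The fallback reverses the polarity of the coupling; it sets out from iodide 22 and iodopyranone 27 and comes back at 29. Zinc insertion into the sp2 C–I bond of 27 (Zn dust, LiCl, THF, rt) gives the pyranonylzinc iodide F10. F10 is coupled with the primary alkyl iodide 22 under Ni(acac)2/4-fluorostyrene catalysis (THF/NMP, −15 °C), a known coupling of functionalised arylzinc reagents with primary alkyl iodides, to give 29.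

Further compounds
F1 | step 10 | (4E,8Z,12Z)-14-[(tert-butyldiphenylsilyl)oxy]-12-iodo-4,8-dimethyltetradeca-4,8,12-trienoic acid | OC(=O)CC/C(C)=C/CC/C(C)=C\CC/C(I)=C/CO[Si](c1ccccc1)(c1ccccc1)C(C)(C)C
F2 | step 10 | bromo γ-lactone (C4–O lactone, C3–Br anti; alkenyl iodide chain) | O=C1CC[C@@](C)(O1)[C@@H](Br)CC/C(C)=C\CC/C(I)=C/CO[Si](c1ccccc1)(c1ccccc1)C(C)(C)C
F3 | step 10 | trans-3,4-epoxy methyl ester (alkenyl iodide) | COC(=O)CC[C@@]1(C)O[C@@H]1CC/C(C)=C\CC/C(I)=C/CO[Si](c1ccccc1)(c1ccccc1)C(C)(C)C
F4 | step 10 | trans-3,4-epoxy methyl ester (allylsilane) | COC(=O)CC[C@@]1(C)O[C@@H]1CC/C(C)=C\CC/C(C[Si](C)(C)C)=C/CO[Si](c1ccccc1)(c1ccccc1)C(C)(C)C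
F5 | step 10 | 3α-hydroxy analogue of 15 (OH in place of Br) | C=C1CC[C@H]2[C@@](C)(CCC(=O)OC)[C@H](O)CC[C@@]2(C)[C@H]1CO[Si](c1ccccc1)(c1ccccc1)C(C)(C)C
F6 | step 10 | 3-oxo cis-decalin ester | C=C1CC[C@H]2[C@@](C)(CCC(=O)OC)C(=O)CC[C@@]2(C)[C@H]1CO[Si](c1ccccc1)(c1ccccc1)C(C)(C)C
F7 | step 10 | 3β-hydroxy cis-decalin ester (formed as its alkoxide) | C=C1CC[C@H]2[C@@](C)(CCC(=O)OC)[C@@H](O)CC[C@@]2(C)[C@H]1CO[Si](c1ccccc1)(c1ccccc1)C(C)(C)C
F8 | step 11 | Δ2-ene acid (C2=C3 alkene, C15 acid) | C=C1CC[C@H]2[C@@](C)(CCC(=O)O)C=CC[C@@]2(C)[C@H]1CO[Si](c1ccccc1)(c1ccccc1)C(C)(C)C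
F9 | step 11 | 2α-iodo δ-lactone (O3 β, iodine at C2 α) | C=C1CC[C@H]2[C@@]3(C)CCC(=O)O[C@H]3[C@H](I)C[C@@]2(C)[C@H]1CO[Si](c1ccccc1)(c1ccccc1)C(C)(C)C
F10 | step 20 | pyranonylzinc iodide from 27 | COC(=O)c1c(C)oc(OC)c([Zn]I)c1=O
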